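(The runs stem from a simulated flask on assumed constants, noise included.)

By 15.0 min, Saturday's run has lost more of its charge than Tuesday's, 42.7 % against 4.00 %, but per litre the three runs agree: 2.69 mM, 2.81 mM and 2.72 mM.

| flask | solid substrate | gas | remark | time |
|---|---|---|---|---|
| Saturday's | 6.3 mM | 12 mM (held) | run made earlier |  |
| Thursday's | 17 mM | 12 mM (held) | run made earlier |  |
| Tuesday's | 68 mM | 12 mM (held) | run made earlier |  |
| amber | 60 mM | 12 mM (held) |  | 30 min |
| violet | 5.0 mM | 12 mM (held) |  | 30 min |
| blue | 12 mM | 12 mM (held) |  | 30 min |
| grey | 20 mM | 12 mM (held) |  | 30 min |
| green | 40 mM | 12 mM (held) |  | 30 min |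
| ochre | 10 mM | 12 mM (held) |  | 30 min |

- Saturday's (time / min: product / %, solid substrate / %): 1.33: 0, 95.7; 3.00: 0, 89.5; 6.00: 4.1, 82.5; 15.0: 14.8, 57.3
- Thursday's (time / min: product / %, solid substrate / %): 1.33: 0, 100.1; 3.00: 1.0, 96.6; 6.00: 0, 93.0; 15.0: 6.6, 83.5
- Tuesday's (time / min: product / %, solid substrate / %): 1.33: 1.6, 100.8; 3.00: 0, 99.6; 6.00: 0.2, 98.9; 15.0: 0, 96.0

(readings scatter by 1 percentage point)

- as a solid, counted per litre of solution: solid substrate
- what was read earlier has a scatter of 1 percentage point, one standard deviation
- at the start none of the gas is in solution
- at the start none of the solid substrate is in solution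
- what has only dissolved of solid substrate counts as not reacted

- all flasks from highest to lowest amount of product, in percent of the solid substrate charged, at 30 min (amber / violet / blue / grey / green / ochre)
- the amount of product, in percent of the solid substrate charged of the flask you put first, at 30 min
- the amount of product, in percent of the solid substrate charged of the flask you put last, at 30 min

The quantity to carry is the loss rate r, the mM of solid substrate leaving the solid per minute, read here as the mean of the three runs, 0.183 mM min⁻¹. These readings show it as zero order in the charge, and this reckoning takes it to hold in the six flasks while solid substrate remains.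

With the main step alone, everything lost from the solid is product: 5.49 mM at 30 min, or 9.13 % in amber. The readings refuse this. At 15.0 min, product averages 1.03 mM over Saturday's and Thursday's runs; Tuesday's scatter is 0.680 mM per point, so it is left aside. A gap of 1.71 mM therefore stands in forms not read. If that gap stopped growing, product would reach 3.78 mM.

But the readings show product rising at only 0.0998 mM min⁻¹ between 6.00 min and 15.0 min, slower than r, so the gap is still widening. Continuing that line gives a reckoned product of 2.52 mM. Violet's charge lasts 27.4 min at r, 2.61 min short of 30 min, and this reckoning treats it like the others. Dividing by the charge gives 50.5 % for violet and 4.21 % for amber, with the order running opposite to the charge.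

The forecast gives violet > ochre > blue > grey > green > amber, with 61 % and 5.2 %, higher at the top than this reckoning, and opens with “The percent figures mislead”.

The flasks stand violet > ochre > blue > grey > green > amber, with violet at 50.7 % and amber at 4.28 %.

    starting material → intermediate A (k = 0.534 min⁻¹)
    coupling partner + intermediate A ⇌ intermediate B (K = 660 M⁻¹, k = 6.34 M⁻¹ min⁻¹)
    intermediate A → product (k = 0.110 min⁻¹)
    gas ⇌ coupling partner, rate k4*(csat - [coupling partner]) (kL = 1.38 min⁻¹)
    solid substrate ⇌ starting material, rate k5*(cs5 - [starting material]) while solid is left; crystals form when [starting material] > cs5 (solubility = 11.0 mM, k = 0.0173 min⁻¹)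

Amber's 4.28 % is 2.57 mM of product, and beside it at 30.0 min stand intermediate A at 1.75 % and intermediate B at 2.63 %. Read at 80 min, amber has lost 14.6 mM from the solid at r, which is 24.3 % of its charge; the flask then holds 75.4 % as solid substrate, which leaves 24.6 % gone from the solid.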